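**Retrosynthetic overview**
1. Butenolide last: ring-closing metathesis C7=C11 between a C6 2-(acetoxymethyl)acrylate and an exocyclic methylene on C7. Rings form in the order ten-membered carbocycle, oxirane, butenolide.
2. The C6 ester comes from Mitsunobu inversion of a threo epoxy alcohol; the C4–C5 oxirane from hydroxyl-directed epoxidation of the macrocyclic Z-allylic alcohol.
3. Ten-membered ring by intramolecular Nozaki–Hiyama–Kishi (NHK) coupling C5–C6 (Z-vinyl iodide onto a 2-methylene aldehyde).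
4. Chain assembly: C2–C3 by enolate allylation with a Z-iodoallyl bromide; C7–C8 by asymmetric NHK coupling of a β-hydroxy aldehyde with 2-bromoacrolein acetal.
5. First stereocentre (C10) and the C9–C10 bond by an organocatalytic cross-aldol of acetaldehyde with butane-2,3-dione.

Assumption: labels C1–C15 are the germacrane positions of the target (C1 ketone, C4–C5 oxirane, C6 lactone carbinol, C7=C11 butenolide alkene, C8 propanoate carbinol, C10 acetoxy carbon, C12 lactone carbonyl, C13 CH2OAc); the target is (4R,5S,6S,8S,10R).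

**Route**

Step 1
Reactants: 1 acetaldehyde; 2 butane-2,3-dione
Product: 3 (3R)-3-hydroxy-3-methyl-4-oxopentanal
Conditions: (S)-α,α-bis[3,5-bis(trifluoromethyl)phenyl]prolinol (15 mol %), 1 (5 equiv), DMF, 4 °C, 48 h
Reagents that add atoms: none
Why: Proposed new method: the diarylprolinol forms the anti-enamine of acetaldehyde, which adds to one carbonyl of the symmetric 1,2-diketone (activated by the neighbouring acetyl group and held by a hydrogen bond to the catalyst hydroxyl) on its Re face to set C10 as R, the first stereocentre; the closest known reaction type is the diarylprolinol-catalysed enamine cross-aldol of acetaldehyde with isatins and other activated ketones, not yet shown for 1,2-diketones.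

Step 2
Reactants: 3 (3R)-3-hydroxy-3-methyl-4-oxopentanal; 4 2-bromo-3,3-diethoxyprop-1-ene
Product: 5 (3R,5S)-7,7-diethoxy-3,5-dihydroxy-3-methyl-6-methylideneheptan-2-one
Conditions: CrCl2 (4 equiv), NiCl2 (2 mol %), chiral 2-(oxazolinyl)anilide sulfonamide ligand (Kishi type, 4.4 equiv), Et3N, THF, rt; aqueous work-up
Reagents that add atoms: none
Why: Asymmetric Nozaki–Hiyama–Kishi coupling: the alkenylchromium adds only to the aldehyde (ketone and free hydroxyl tolerated), and the chromium-bound sulfonamide ligand, used in the antipode that gives the S carbinol, sets C8 by reagent control.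

Step 3
Reactants: 6 prop-2-yn-1-ol
Product: 7 (2Z)-3-iodo-2-methylprop-2-en-1-ol
Conditions: MeMgBr (2.5 equiv), CuI (10 mol %), Et2O, −10 °C to rt; then I2, −78 to 0 °C
Reagents that add atoms: methylmagnesium bromide C[Mg]Br; iodine [I][I]
Why: Copper-catalysed anti-carbomagnesiation of the propargylic alkoxide (Duboudin reaction) gives a chelated alkenylmagnesium whose iodinolysis with retention places iodine cis to CH2OH (Z).

Step 4
Reactants: 7 (2Z)-3-iodo-2-methylprop-2-en-1-ol
Product: 8 (1Z)-3-bromo-1-iodo-2-methylprop-1-ene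
Conditions: PBr3 (0.4 equiv), Et2O, 0 °C
Reagents that add atoms: phosphorus tribromide BrP(Br)Br
Why: SN2 bromination of the primary allylic alcohol, which leaves the alkene geometry untouched.

Step 5
Reactants: 5 (3R,5S)-7,7-diethoxy-3,5-dihydroxy-3-methyl-6-methylideneheptan-2-one; 8 (1Z)-3-bromo-1-iodo-2-methylprop-1-ene
Product: 9 (3S,5R,9Z)-1,1-diethoxy-3,5-dihydroxy-10-iodo-5,9-dimethyl-2-methylidenedec-9-en-6-one
Conditions: LiN(iPr)2 (3.2 equiv), THF, −78 °C; then 8, −78 to −30 °C
Reagents that add atoms: none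
Why: Enolate alkylation: after the two hydroxyls only the ketone methyl can be deprotonated (the other α-carbon is quaternary), and the lithium enolate is C-allylated by SN2 at the primary bromide with the Z-iodoalkene intact, the lithium alkoxides being too weakly nucleophilic to compete at low temperature.

Step 6
Reactants: 9 (3S,5R,9Z)-1,1-diethoxy-3,5-dihydroxy-10-iodo-5,9-dimethyl-2-methylidenedec-9-en-6-one
Product: 11 (3S,5R,9Z)-5-(acetyloxy)-1,1-diethoxy-10-iodo-5,9-dimethyl-2-methylidene-6-oxodec-9-en-3-yl propanoate, via C8 mono-propanoate 10 (not isolated)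
Conditions: (EtCO)2O (1.2 equiv), pyridine, CH2Cl2, 0 °C; then Ac2O (5 equiv), DMAP, Et3N, 40 °C
Reagents that add atoms: propanoic anhydride CCC(=O)OC(=O)CC; acetic anhydride CC(=O)OC(C)=O
Why: Acylation: the secondary allylic alcohol is esterified far faster than the tertiary ketol hydroxyl, which then needs DMAP catalysis and warming to take the acetyl group.

Step 7
Reactants: 11 (3S,5R,9Z)-5-(acetyloxy)-1,1-diethoxy-10-iodo-5,9-dimethyl-2-methylidene-6-oxodec-9-en-3-yl propanoate
Product: 12 (3S,5R,9Z)-5-(acetyloxy)-10-iodo-5,9-dimethyl-2-methylidene-1,6-dioxodec-9-en-3-yl propanoate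
Conditions: PPTS (20 mol %), acetone/H2O (10:1), 40 °C
Reagents that add atoms: water O
Why: Acid-catalysed acetal hydrolysis frees the C6 aldehyde while the esters, the ketone and the vinyl iodide are stable to the mild acid.

Step 8
Reactants: 12 (3S,5R,9Z)-5-(acetyloxy)-10-iodo-5,9-dimethyl-2-methylidene-1,6-dioxodec-9-en-3-yl propanoate
Product: 13 (1S,3R,7Z,9S)-3-(acetyloxy)-9-hydroxy-3,7-dimethyl-10-methylidene-4-oxocyclodec-7-en-1-yl propanoate
Conditions: CrCl2 (6 equiv), NiCl2 (5 mol %), chiral 2-(oxazolinyl)anilide sulfonamide ligand (6.6 equiv), Et3N, THF/MeCN, 2 mM, rt; aqueous work-up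
Reagents that add atoms: none
Why: Intramolecular Nozaki–Hiyama–Kishi reaction: the Z-alkenylchromium (geometry retained, no β-leaving group) adds 1,2 to the aldehyde rather than to the hindered ketone and closes the ten-membered ring, the ligand antipode being chosen for the C6 carbinol with C6–O anti to C8–O, the sense also expected from 1,3-anti induction by the β-acyloxy group.

Step 9
Reactants: 13 (1S,3R,7Z,9S)-3-(acetyloxy)-9-hydroxy-3,7-dimethyl-10-methylidene-4-oxocyclodec-7-en-1-yl propanoate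
Product: 14 (1S,2R,4S,6R,10R)-6-(acetyloxy)-2-hydroxy-6,10-dimethyl-3-methylidene-7-oxo-11-oxabicyclo[8.1.0]undecan-4-yl propanoate
Conditions: mCPBA (1.2 equiv), CH2Cl2, 0 °C
Reagents that add atoms: 3-chloroperbenzoic acid OOC(=O)c1cccc(Cl)c1
Why: Hydroxyl-directed (Henbest) epoxidation: allylic 1,3-strain with the cis ring carbon C3 holds H6 in the alkene plane, so the hydrogen-bonded peracid attacks the face syn to the hydroxyl and gives the threo cis-oxirane with C4 R and C5 S, the trisubstituted alkene reacting before the exocyclic methylene.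

Step 10
Reactants: 15 2-(bromomethyl)prop-2-enoic acid
Product: 16 2-[(acetyloxy)methyl]prop-2-enoic acid
Conditions: NaOAc (1.5 equiv), AcOH, 60 °C
Reagents that add atoms: sodium acetate CC(=O)[O-].[Na+]
Why: Nucleophilic displacement of the allylic bromide by acetate, in which the SN2 and SN2′ paths give the same product.

Step 11
Reactants: 14 (1S,2R,4S,6R,10R)-6-(acetyloxy)-2-hydroxy-6,10-dimethyl-3-methylidene-7-oxo-11-oxabicyclo[8.1.0]undecan-4-yl propanoate; 16 2-[(acetyloxy)methyl]prop-2-enoic acid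
Product: 17 (1S,2S,4S,6R,10R)-6-(acetyloxy)-6,10-dimethyl-3-methylidene-7-oxo-4-(propanoyloxy)-11-oxabicyclo[8.1.0]undecan-2-yl 2-[(acetyloxy)methyl]prop-2-enoate
Conditions: PPh3, DIAD (mixed first), then 14 and 16, THF, 0 °C to rt
Reagents that add atoms: none
Why: Mitsunobu esterification: the carboxylate displaces the activated oxygen by SN2 with inversion at C6, turning the threo epoxy alcohol into the erythro ester with C6 S as in the target.

Step 12
Reactants: 17 (1S,2S,4S,6R,10R)-6-(acetyloxy)-6,10-dimethyl-3-methylidene-7-oxo-4-(propanoyloxy)-11-oxabicyclo[8.1.0]undecan-2-yl 2-[(acetyloxy)methyl]prop-2-enoate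
Product: 18 (4R,5S,6S,8S,10R)-10,13-bis(acetyloxy)-4,5-epoxy-1-oxo-8-(propanoyloxy)germacr-7(11)-en-12,6-olide (the target)
Conditions: RuCl2(1,3-di-o-tolylimidazolidin-2-ylidene)(=CH-C6H4-2-OiPr) (Stewart–Grubbs catalyst, 15 mol %), toluene, 2 mM, 80 °C
Reagents that add atoms: none
Why: Ring-closing metathesis with a ruthenium alkylidene built for tetrasubstituted olefins joins the two 1,1-disubstituted alkenes into the five-membered butenolide with loss of ethene under neutral conditions, so the base-sensitive epoxy butenolide is made last and no stereocentre is touched.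

**Compound list**
1 | acetaldehyde | CC=O | starting material
2 | butane-2,3-dione | CC(=O)C(C)=O | starting material
3 | (3R)-3-hydroxy-3-methyl-4-oxopentanal | O=CC[C@@](C)(O)C(C)=O | intermediate
4 | 2-bromo-3,3-diethoxyprop-1-ene (2-bromoacrolein diethyl acetal) | C=C(Br)C(OCC)OCC | starting material
5 | (3R,5S)-7,7-diethoxy-3,5-dihydroxy-3-methyl-6-methylideneheptan-2-one | O[C@@H](C[C@@](C)(O)C(C)=O)C(=C)C(OCC)OCC | intermediate
6 | prop-2-yn-1-ol | C#CCO | starting material
7 | (2Z)-3-iodo-2-methylprop-2-en-1-ol | OC/C(C)=C\I | intermediate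
8 | (1Z)-3-bromo-1-iodo-2-methylprop-1-ene | BrC/C(C)=C\I | intermediate
9 | (3S,5R,9Z)-1,1-diethoxy-3,5-dihydroxy-10-iodo-5,9-dimethyl-2-methylidenedec-9-en-6-one | O[C@@H](C[C@@](C)(O)C(=O)CC/C(C)=C\I)C(=C)C(OCC)OCC | intermediate
10 | (3S,5R,9Z)-1,1-diethoxy-5-hydroxy-10-iodo-5,9-dimethyl-2-methylidene-6-oxodec-9-en-3-yl propanoate | CCC(=O)O[C@@H](C[C@@](C)(O)C(=O)CC/C(C)=C\I)C(=C)C(OCC)OCC | intermediate
11 | (3S,5R,9Z)-5-(acetyloxy)-1,1-diethoxy-10-iodo-5,9-dimethyl-2-methylidene-6-oxodec-9-en-3-yl propanoate | CCC(=O)O[C@@H](C[C@@](C)(OC(C)=O)C(=O)CC/C(C)=C\I)C(=C)C(OCC)OCC | intermediate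
12 | (3S,5R,9Z)-5-(acetyloxy)-10-iodo-5,9-dimethyl-2-methylidene-1,6-dioxodec-9-en-3-yl propanoate | CCC(=O)O[C@@H](C[C@@](C)(OC(C)=O)C(=O)CC/C(C)=C\I)C(=C)C=O | intermediate
13 | (1S,3R,7Z,9S)-3-(acetyloxy)-9-hydroxy-3,7-dimethyl-10-methylidene-4-oxocyclodec-7-en-1-yl propanoate | CCC(=O)O[C@H]1C[C@@](C)(OC(C)=O)C(=O)CC/C(C)=C\[C@H](O)C1=C | intermediate
14 | (1S,2R,4S,6R,10R)-6-(acetyloxy)-2-hydroxy-6,10-dimethyl-3-methylidene-7-oxo-11-oxabicyclo[8.1.0]undecan-4-yl propanoate | CCC(=O)O[C@H]1C[C@@](C)(OC(C)=O)C(=O)CC[C@@]2(C)O[C@H]2[C@H](O)C1=C | intermediate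
15 | 2-(bromomethyl)prop-2-enoic acid | OC(=O)C(=C)CBr | starting material
16 | 2-[(acetyloxy)methyl]prop-2-enoic acid | CC(=O)OCC(=C)C(=O)O | intermediate
17 | (1S,2S,4S,6R,10R)-6-(acetyloxy)-6,10-dimethyl-3-methylidene-7-oxo-4-(propanoyloxy)-11-oxabicyclo[8.1.0]undecan-2-yl 2-[(acetyloxy)methyl]prop-2-enoate | CCC(=O)O[C@H]1C[C@@](C)(OC(C)=O)C(=O)CC[C@@]2(C)O[C@H]2[C@@H](OC(=O)C(=C)COC(C)=O)C1=C | intermediate
18 | (4R,5S,6S,8S,10R)-10,13-bis(acetyloxy)-4,5-epoxy-1-oxo-8-(propanoyloxy)germacr-7(11)-en-12,6-olide | CCC(=O)O[C@H]1C[C@@](C)(OC(C)=O)C(=O)CC[C@@]2(C)O[C@H]2[C@H]2OC(=O)C(COC(C)=O)=C12 | target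

**Step count and risks**

Total steps: 12. Longest linear sequence: 9 (steps 1, 2, 5, 6, 7, 8, 9, 11, 12).

The three steps most likely to fail:

First, step 1, the proposed new aldol. The diketone may condense with the amine catalyst or with itself, and the sense and level of induction are untested. The fallback uses known chemistry, sets out from 2 and returns at 3. A Mukaiyama aldol of 2 with 1-(tert-butylsulfanyl)-1-[(trimethylsilyl)oxy]ethene, catalysed by Cu(OTf)2 with the (R,R)-tBu-box ligand (THF, −78 °C), gives the silyl ether S-tert-butyl (3R)-3-methyl-4-oxo-3-[(trimethylsilyl)oxy]pentanethioate F1. Dilute HCl frees S-tert-butyl (3R)-3-hydroxy-3-methyl-4-oxopentanethioate F2. Fukuyama reduction (Et3SiH, Pd/C, acetone) then gives aldehyde 3.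

Second, step 8, the ten-membered NHK closure. Medium-ring strain, oligomerisation, and attack of the alkenylchromium on the C1 ketone (a five-membered closure) are the risks. The fallback closes the ring by olefin metathesis instead; it sets out from 5 and returns at 13. Alkylation of 5 with 3-bromo-2-methylprop-1-ene (LiN(iPr)2, as in step 5) gives (3S,5R)-1,1-diethoxy-3,5-dihydroxy-5,9-dimethyl-2-methylidenedec-9-en-6-one F3. Propanoylation gives (3S,5R)-1,1-diethoxy-5-hydroxy-5,9-dimethyl-2-methylidene-6-oxodec-9-en-3-yl propanoate F4, which is acetylated in the same flask to (3S,5R)-5-(acetyloxy)-1,1-diethoxy-5,9-dimethyl-2-methylidene-6-oxodec-9-en-3-yl propanoate F5. PPTS hydrolysis gives (3S,5R)-5-(acetyloxy)-5,9-dimethyl-2-methylidene-1,6-dioxodec-9-en-3-yl propanoate F6. Asymmetric NHK vinylation with bromoethene (CrCl2, NiCl2, the chiral sulfonamide ligand) gives (3S,5S,7R)-7-(acetyloxy)-3-hydroxy-7,11-dimethyl-4-methylidene-8-oxododeca-1,11-dien-5-yl propanoate F7; here no alkenylmetal is tethered to the ketone. Ring-closing metathesis of the vinyl and isopropenyl groups (second-generation Grubbs catalyst, toluene, high dilution, 80 °C) then gives the Z-cyclodecene 13.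

Third, step 12, the metathesis to a tetrasubstituted butenolide on a hindered macrocycle. The fallback builds the alkene by olefination; it sets out from 14 and returns at 18. Mitsunobu esterification of 14 with 2-(diethoxyphosphoryl)prop-2-enoic acid (PPh3, DIAD) gives the inverted ester (1S,2S,4S,6R,10R)-6-(acetyloxy)-6,10-dimethyl-3-methylidene-7-oxo-4-(propanoyloxy)-11-oxabicyclo[8.1.0]undecan-2-yl 2-(diethoxyphosphoryl)prop-2-enoate F8. Ozonolysis of the ring methylene (O3, CH2Cl2, −78 °C; Me2S), which spares the electron-poor phosphonoacrylate, gives the ketone (1S,2R,4S,6R,10R)-6-(acetyloxy)-6,10-dimethyl-3,7-dioxo-4-(propanoyloxy)-11-oxabicyclo[8.1.0]undecan-2-yl 2-(diethoxyphosphoryl)prop-2-enoate F9. CsOAc (18-crown-6, MeCN) then adds acetate to the vinylphosphonate, and the phosphonate carbanion closes onto the C7 ketone (intramolecular Horner–Wadsworth–Emmons) to give 18.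

**Further compounds**
F1 | step 1 | S-tert-butyl (3R)-3-methyl-4-oxo-3-[(trimethylsilyl)oxy]pentanethioate | CC(C)(C)SC(=O)C[C@@](C)(O[Si](C)(C)C)C(C)=O
F2 | step 1 | S-tert-butyl (3R)-3-hydroxy-3-methyl-4-oxopentanethioate | CC(C)(C)SC(=O)C[C@@](C)(O)C(C)=O
F3 | step 8 | (3S,5R)-1,1-diethoxy-3,5-dihydroxy-5,9-dimethyl-2-methylidenedec-9-en-6-one | O[C@@H](C[C@@](C)(O)C(=O)CCC(C)=C)C(=C)C(OCC)OCC
F4 | step 8 | (3S,5R)-1,1-diethoxy-5-hydroxy-5,9-dimethyl-2-methylidene-6-oxodec-9-en-3-yl propanoate | CCC(=O)O[C@@H](C[C@@](C)(O)C(=O)CCC(C)=C)C(=C)C(OCC)OCC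
F5 | step 8 | (3S,5R)-5-(acetyloxy)-1,1-diethoxy-5,9-dimethyl-2-methylidene-6-oxodec-9-en-3-yl propanoate | CCC(=O)O[C@@H](C[C@@](C)(OC(C)=O)C(=O)CCC(C)=C)C(=C)C(OCC)OCC
F6 | step 8 | (3S,5R)-5-(acetyloxy)-5,9-dimethyl-2-methylidene-1,6-dioxodec-9-en-3-yl propanoate | CCC(=O)O[C@@H](C[C@@](C)(OC(C)=O)C(=O)CCC(C)=C)C(=C)C=O
F7 | step 8 | (3S,5S,7R)-7-(acetyloxy)-3-hydroxy-7,11-dimethyl-4-methylidene-8-oxododeca-1,11-dien-5-yl propanoate | CCC(=O)O[C@@H](C[C@@](C)(OC(C)=O)C(=O)CCC(C)=C)C(=C)[C@@H](O)C=C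
F8 | step 12 | (1S,2S,4S,6R,10R)-6-(acetyloxy)-6,10-dimethyl-3-methylidene-7-oxo-4-(propanoyloxy)-11-oxabicyclo[8.1.0]undecan-2-yl 2-(diethoxyphosphoryl)prop-2-enoate | CCC(=O)O[C@H]1C[C@@](C)(OC(C)=O)C(=O)CC[C@@]2(C)O[C@H]2[C@@H](OC(=O)C(=C)P(=O)(OCC)OCC)C1=C
F9 | step 12 | (1S,2R,4S,6R,10R)-6-(acetyloxy)-6,10-dimethyl-3,7-dioxo-4-(propanoyloxy)-11-oxabicyclo[8.1.0]undecan-2-yl 2-(diethoxyphosphoryl)prop-2-enoate | CCC(=O)O[C@H]1C[C@@](C)(OC(C)=O)C(=O)CC[C@@]2(C)O[C@H]2[C@@H](OC(=O)C(=C)P(=O)(OCC)OCC)C1=O
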